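## Retrosynthetic overview

1. The only ring of the target, the dihydropyranone, is closed last by lactonisation of a (Z)-5-hydroxy-2-enoate, made from the 2-ynoate by cis-semihydrogenation.
2. C7–OH and C11–OH come from two ketones, both reduced 1,3-syn in one operation under the direction of C5–OH and C9–OH.
3. C3–C4: lithium ethyl propiolate (a β-acyl vinyl anion equivalent) opens a terminal C4/C5 epoxide.
4. Key step, C6–C7 and C7–C8: a 2-silyl-1,3-dithiane acts as a carbonyl dianion linchpin that joins two epoxide CH2 termini in one flask (Brook relay); C5 and C9 both come from (R)-epichlorohydrin.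
5. C10–C11 and C11–C12: 1,3-dithiane is alkylated with 1-bromopentadecane, then with (R)-epichlorohydrin.

Assumption: atom labels C1–C26 are those of the open-chain acid (C1 lactone carbonyl, C5 ring CH–O, C26 terminal CH3); the SMILES is read as (6S)-6-[(2R,4R,6R)-2,4,6-trihydroxyhenicosyl]-5,6-dihydro-2H-pyran-2-one, the all-syn C5/C7/C9/C11 isomer.

## Route

Step 1
Reactants: 1 1,3-dithiane; 2 1-bromopentadecane; 3 (R)-epichlorohydrin
Product: 8 2-[(2R)-oxiran-2-ylmethyl]-2-pentadecyl-1,3-dithiane, via 2-lithio-1,3-dithiane 4 (not isolated), via 2-pentadecyl-1,3-dithiane 5 (not isolated), via 2-lithio-2-pentadecyl-1,3-dithiane 6 (not isolated), via C9 chlorohydrin alkoxide 7 (not isolated)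
Conditions: n-BuLi (1.0 equiv), THF, −30 °C; 2, −78 °C to rt; n-BuLi (1.05 equiv), −20 °C, 3 h; 3, −78 °C to rt, 12 h
Reagents that add atoms: none
Why: Corey–Seebach dithiane alkylation run twice in one flask: the lithiated dithiane displaces the primary bromide, the relithiated 2-alkyl dithiane opens (R)-epichlorohydrin at its unsubstituted epoxide carbon, and the chlorohydrin alkoxide closes (intramolecular Williamson) to the new terminal epoxide without touching the stereocentre, so C9 is bought as (R)-epichlorohydrin.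

Step 2
Reactants: 9 2-(tert-butyldimethylsilyl)-1,3-dithiane; 8 2-[(2R)-oxiran-2-ylmethyl]-2-pentadecyl-1,3-dithiane; 3 (R)-epichlorohydrin
Product: 14 (2R)-2-({2-[(2R)-2-[(tert-butyldimethylsilyl)oxy]-3-(2-pentadecyl-1,3-dithian-2-yl)propyl]-1,3-dithian-2-yl}methyl)oxirane, via lithiated silyl dithiane 10 (not isolated), via C9 lithium alkoxide 11 (not isolated), via Brook-rearranged dithianyllithium 12 (not isolated), via C5 chlorohydrin alkoxide 13 (not isolated)
Conditions: t-BuLi, Et2O, −78 to −45 °C; 8, −78 to −25 °C; then 3, HMPA, −78 °C to rt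
Reagents that add atoms: none
Why: Tietze–Smith linchpin coupling (anion relay): the lithiated silyl dithiane opens the epoxide of 8 at CH2 in Et2O, HMPA then triggers a 1,4-Brook rearrangement (C to O silyl shift) that unveils a new dithiane anion, and this opens (R)-epichlorohydrin at its epoxide CH2 before the chlorohydrin alkoxide closes to the (R)-epoxide, so the dithiane carbon (C7) is bonded to two formerly electrophilic carbons and both C9 and C5 keep the configuration of (R)-epichlorohydrin.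

Step 3
Reactants: 15 ethyl propiolate; 14 (2R)-2-({2-[(2R)-2-[(tert-butyldimethylsilyl)oxy]-3-(2-pentadecyl-1,3-dithian-2-yl)propyl]-1,3-dithian-2-yl}methyl)oxirane
Product: 17 ethyl (5S)-6-{2-[(2R)-2-[(tert-butyldimethylsilyl)oxy]-3-(2-pentadecyl-1,3-dithian-2-yl)propyl]-1,3-dithian-2-yl}-5-hydroxyhex-2-ynoate, via lithium ethyl propiolate 16 (not isolated)
Conditions: 15 (4 equiv), n-BuLi, THF, −78 °C; BF3·OEt2; 14, −78 °C, 2 h; aq NH4Cl
Reagents that add atoms: none
Why: Yamaguchi–Hirao alkynylation: the BF3-activated terminal epoxide is opened at CH2 by lithium ethyl propiolate, so C5 keeps its configuration (the descriptor becomes S only by CIP priority) and C1–C3 arrive at the acid oxidation level.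

Step 4
Reactants: 17 ethyl (5S)-6-{2-[(2R)-2-[(tert-butyldimethylsilyl)oxy]-3-(2-pentadecyl-1,3-dithian-2-yl)propyl]-1,3-dithian-2-yl}-5-hydroxyhex-2-ynoate
Product: 19 ethyl (5S,9R)-5,9-dihydroxy-7,11-dioxohexacos-2-ynoate, via silyl ether diketone 18 (not isolated)
Conditions: PhI(OCOCF3)2 (3 equiv), MeCN/H2O (9:1), 0 °C, 20 min; then 48% aq HF, 0 °C to rt; crude product used at once
Reagents that add atoms: water, O
Why: Oxidative dethioketalisation with PhI(OCOCF3)2 converts both dithianes to ketones under metal-free, weakly acidic conditions that tolerate the ynoate and the free alcohol, and HF then cleaves the secondary silyl ether (fluoride desilylation) so that both β-hydroxyls are free to direct step 5.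

Step 5
Reactants: 19 ethyl (5S,9R)-5,9-dihydroxy-7,11-dioxohexacos-2-ynoate
Product: 20 ethyl (5S,7S,9R,11R)-5,7,9,11-tetrahydroxyhexacos-2-ynoate
Conditions: Et2BOMe (2.5 equiv), THF/MeOH (4:1), −78 °C, 30 min; NaBH4, −78 °C, 4 h; AcOH; MeOH co-evaporation
Reagents that add atoms: none
Why: Twofold Narasaka–Prasad reduction: each ketone sits in a six-membered Et2B chelate with a β-hydroxyl (O5 to the C7 ketone, O9 to the C11 ketone) and takes external hydride to give the 1,3-syn diol, and because C5 and C9 are already 1,5-syn, the new centres C7 and C11 complete the all-syn array.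

Step 6
Reactants: 20 ethyl (5S,7S,9R,11R)-5,7,9,11-tetrahydroxyhexacos-2-ynoate
Product: 22 (6S)-6-[(2R,4R,6R)-2,4,6-trihydroxyhenicosyl]-5,6-dihydro-2H-pyran-2-one, via Z-enoate 21 (not isolated)
Conditions: H2 (1 atm), Pd/CaCO3 poisoned with Pb(OAc)2 (Lindlar catalyst), quinoline, EtOAc, rt; filter; PPTS (0.2 equiv), PhH, 60 °C
Reagents that add atoms: none
Why: Cis-semihydrogenation over lead-poisoned Pd/CaCO3 (Lindlar reduction) gives the Z-enoate, whose C5 hydroxyl then lactonises by acid-catalysed transesterification to the six-membered unsaturated lactone; no stereocentre is touched.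

## Compound list

1 | 1,3-dithiane | C1SCCCS1 | starting material
2 | 1-bromopentadecane | CCCCCCCCCCCCCCCBr | starting material
3 | (R)-epichlorohydrin, (2R)-2-(chloromethyl)oxirane | ClC[C@H]1CO1 | starting material
4 | 2-lithio-1,3-dithiane | [Li]C1SCCCS1 | intermediate
5 | 2-pentadecyl-1,3-dithiane | CCCCCCCCCCCCCCCC1SCCCS1 | intermediate
6 | 2-lithio-2-pentadecyl-1,3-dithiane | CCCCCCCCCCCCCCCC1([Li])SCCCS1 | intermediate
7 | lithium (2R)-1-chloro-3-(2-pentadecyl-1,3-dithian-2-yl)propan-2-olate | CCCCCCCCCCCCCCCC1(C[C@@H](O[Li])CCl)SCCCS1 | intermediate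
8 | 2-[(2R)-oxiran-2-ylmethyl]-2-pentadecyl-1,3-dithiane | CCCCCCCCCCCCCCCC1(C[C@@H]2CO2)SCCCS1 | intermediate
9 | 2-(tert-butyldimethylsilyl)-1,3-dithiane | CC(C)(C)[Si](C)(C)C1SCCCS1 | starting material
10 | 2-lithio-2-(tert-butyldimethylsilyl)-1,3-dithiane | CC(C)(C)[Si](C)(C)C1([Li])SCCCS1 | intermediate
11 | lithium (2R)-1-[2-(tert-butyldimethylsilyl)-1,3-dithian-2-yl]-3-(2-pentadecyl-1,3-dithian-2-yl)propan-2-olate | CCCCCCCCCCCCCCCC1(C[C@@H](O[Li])CC2([Si](C)(C)C(C)(C)C)SCCCS2)SCCCS1 | intermediate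
12 | 2-lithio-2-[(2S)-2-[(tert-butyldimethylsilyl)oxy]-3-(2-pentadecyl-1,3-dithian-2-yl)propyl]-1,3-dithiane (same centre as in 11; descriptor changes by CIP priority only) | CCCCCCCCCCCCCCCC1(C[C@@H](O[Si](C)(C)C(C)(C)C)CC2([Li])SCCCS2)SCCCS1 | intermediate
13 | lithium (2R)-1-chloro-3-{2-[(2R)-2-[(tert-butyldimethylsilyl)oxy]-3-(2-pentadecyl-1,3-dithian-2-yl)propyl]-1,3-dithian-2-yl}propan-2-olate | CCCCCCCCCCCCCCCC1(C[C@@H](O[Si](C)(C)C(C)(C)C)CC2(C[C@@H](O[Li])CCl)SCCCS2)SCCCS1 | intermediate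
14 | (2R)-2-({2-[(2R)-2-[(tert-butyldimethylsilyl)oxy]-3-(2-pentadecyl-1,3-dithian-2-yl)propyl]-1,3-dithian-2-yl}methyl)oxirane | CCCCCCCCCCCCCCCC1(C[C@@H](O[Si](C)(C)C(C)(C)C)CC2(C[C@@H]3CO3)SCCCS2)SCCCS1 | intermediate
15 | ethyl propiolate (ethyl prop-2-ynoate) | C#CC(=O)OCC | starting material
16 | lithium ethyl propiolate (ethyl 3-lithioprop-2-ynoate) | [Li]C#CC(=O)OCC | intermediate
17 | ethyl (5S)-6-{2-[(2R)-2-[(tert-butyldimethylsilyl)oxy]-3-(2-pentadecyl-1,3-dithian-2-yl)propyl]-1,3-dithian-2-yl}-5-hydroxyhex-2-ynoate | CCCCCCCCCCCCCCCC1(C[C@@H](O[Si](C)(C)C(C)(C)C)CC2(C[C@@H](O)CC#CC(=O)OCC)SCCCS2)SCCCS1 | intermediate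
18 | ethyl (5S,9R)-9-[(tert-butyldimethylsilyl)oxy]-5-hydroxy-7,11-dioxohexacos-2-ynoate | CCCCCCCCCCCCCCCC(=O)C[C@@H](O[Si](C)(C)C(C)(C)C)CC(=O)C[C@@H](O)CC#CC(=O)OCC | intermediate
19 | ethyl (5S,9R)-5,9-dihydroxy-7,11-dioxohexacos-2-ynoate | CCCCCCCCCCCCCCCC(=O)C[C@@H](O)CC(=O)C[C@@H](O)CC#CC(=O)OCC | intermediate
20 | ethyl (5S,7S,9R,11R)-5,7,9,11-tetrahydroxyhexacos-2-ynoate (all-syn) | CCCCCCCCCCCCCCC[C@@H](O)C[C@@H](O)C[C@@H](O)C[C@@H](O)CC#CC(=O)OCC | intermediate
21 | ethyl (2Z,5S,7S,9R,11R)-5,7,9,11-tetrahydroxyhexacos-2-enoate | CCCCCCCCCCCCCCC[C@@H](O)C[C@@H](O)C[C@@H](O)C[C@@H](O)C/C=C\C(=O)OCC | intermediate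
22 | (6S)-6-[(2R,4R,6R)-2,4,6-trihydroxyhenicosyl]-5,6-dihydro-2H-pyran-2-one (CNP0231118.1) | CCCCCCCCCCCCCCC[C@@H](O)C[C@@H](O)C[C@@H](O)C[C@@H]1CC=CC(=O)O1 | target

## Step count and risks

Total step count: 6. Longest linear sequence: 6 steps (1 → 8 → 14 → 17 → 19 → 20 → 22).

Three steps most likely to fail:

Step 2. The relay can stall (incomplete silyl shift, proton quench of 12), and in HMPA a direct chloride displacement on 3 would invert the sense at C5. The fallback sets out from 8 and comes back at 14, with no silyl relay. 2-Lithio-1,3-dithiane 4 (n-BuLi, THF, −78 to 0 °C) opens 8 to the alcohol (2S)-1-(1,3-dithian-2-yl)-3-(2-pentadecyl-1,3-dithian-2-yl)propan-2-ol F1. TBSOTf and 2,6-lutidine in CH2Cl2 give tert-butyl{[(2S)-1-(1,3-dithian-2-yl)-3-(2-pentadecyl-1,3-dithian-2-yl)propan-2-yl]oxy}dimethylsilane F2. Metalation with t-BuLi in THF at −78 °C then forms 12 as a discrete species, which is alkylated with 3 in THF to give 14 by way of 13. The S descriptor in F1 and F2 is a CIP priority change; the centre is the same as in 11.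

Step 3. Lithium ethyl propiolate is a weak and thermally labile nucleophile, and BF3 may be tied up by the four sulfur atoms. The fallback sets out from 14 and comes back at 22, using a more nucleophilic acetylide and setting the C1 oxidation level last.
- Commercial tert-butyldimethyl(prop-2-yn-1-yloxy)silane and n-BuLi give lithium 3-[(tert-butyldimethylsilyl)oxy]prop-1-yn-1-ide F3, which with BF3·OEt2 opens 14 to (2S)-5-[(tert-butyldimethylsilyl)oxy]-1-{2-[(2R)-2-[(tert-butyldimethylsilyl)oxy]-3-(2-pentadecyl-1,3-dithian-2-yl)propyl]-1,3-dithian-2-yl}pent-3-yn-2-ol F4.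
- PhI(OCOCF3)2 in wet MeCN gives (5S,9R)-1,9-bis[(tert-butyldimethylsilyl)oxy]-5-hydroxyhexacos-2-yne-7,11-dione F5, and aqueous HF in the same flask gives (5S,9R)-1,5,9-trihydroxyhexacos-2-yne-7,11-dione F6.
- Twofold Et2BOMe/NaBH4 reduction, with no hydride-sensitive ynoate present, gives (5S,7S,9R,11R)-hexacos-2-yne-1,5,7,9,11-pentol F7.
- Semihydrogenation over Pd/CaCO3 poisoned with Pb(OAc)2 gives (2Z,5S,7S,9R,11R)-hexacos-2-ene-1,5,7,9,11-pentol F8.
- TEMPO (catalytic) and PhI(OAc)2 in CH2Cl2 oxidise only the primary allylic alcohol to (2Z,5S,7S,9R,11R)-5,7,9,11-tetrahydroxyhexacos-2-enal F9. This closes onto the C5 hydroxyl as the lactol (6S)-6-[(2R,4R,6R)-2,4,6-trihydroxyhenicosyl]-5,6-dihydro-2H-pyran-2-ol F10, which is oxidised on to 22.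

Step 5. Two ketones must each find their own β-hydroxyl; C9–OH is β to both, so a mis-chelated C11 ketone would be reduced without control, and hydride may also add to the ynoate. The fallback sets out from 18 and comes back at 20, with the two reductions done one at a time and gated by the silyl group.
- Step 4 is stopped before the HF stage and 18 is isolated.
- Et2BOMe and NaBH4 (about 1 equiv each, −78 °C) reduce only the C7 ketone, the only one with a free β-hydroxyl, to give ethyl (5S,7S,9S)-9-[(tert-butyldimethylsilyl)oxy]-5,7-dihydroxy-11-oxohexacos-2-ynoate F11.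
- Aqueous HF in MeCN frees C9–OH to give ethyl (5S,7S,9S)-5,7,9-trihydroxy-11-oxohexacos-2-ynoate F12.
- A second Narasaka–Prasad reduction, now with one ketone and one possible chelate, gives 20. The 9S descriptor in F11 and F12 is again a priority change only.

Further compounds
F1 | step 2 | (2S)-1-(1,3-dithian-2-yl)-3-(2-pentadecyl-1,3-dithian-2-yl)propan-2-ol | CCCCCCCCCCCCCCCC1(C[C@@H](O)CC2SCCCS2)SCCCS1
F2 | step 2 | tert-butyl{[(2S)-1-(1,3-dithian-2-yl)-3-(2-pentadecyl-1,3-dithian-2-yl)propan-2-yl]oxy}dimethylsilane | CCCCCCCCCCCCCCCC1(C[C@@H](O[Si](C)(C)C(C)(C)C)CC2SCCCS2)SCCCS1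
F3 | step 3 | lithium 3-[(tert-butyldimethylsilyl)oxy]prop-1-yn-1-ide | [Li]C#CCO[Si](C)(C)C(C)(C)C
F4 | step 3 | (2S)-5-[(tert-butyldimethylsilyl)oxy]-1-{2-[(2R)-2-[(tert-butyldimethylsilyl)oxy]-3-(2-pentadecyl-1,3-dithian-2-yl)propyl]-1,3-dithian-2-yl}pent-3-yn-2-ol | CCCCCCCCCCCCCCCC1(C[C@@H](O[Si](C)(C)C(C)(C)C)CC2(C[C@@H](O)CC#CCO[Si](C)(C)C(C)(C)C)SCCCS2)SCCCS1
F5 | step 3 | (5S,9R)-1,9-bis[(tert-butyldimethylsilyl)oxy]-5-hydroxyhexacos-2-yne-7,11-dione | CCCCCCCCCCCCCCCC(=O)C[C@@H](O[Si](C)(C)C(C)(C)C)CC(=O)C[C@@H](O)CC#CCO[Si](C)(C)C(C)(C)C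
F6 | step 3 | (5S,9R)-1,5,9-trihydroxyhexacos-2-yne-7,11-dione | CCCCCCCCCCCCCCCC(=O)C[C@@H](O)CC(=O)C[C@@H](O)CC#CCO
F7 | step 3 | (5S,7S,9R,11R)-hexacos-2-yne-1,5,7,9,11-pentol | CCCCCCCCCCCCCCC[C@@H](O)C[C@@H](O)C[C@@H](O)C[C@@H](O)CC#CCO
F8 | step 3 | (2Z,5S,7S,9R,11R)-hexacos-2-ene-1,5,7,9,11-pentol | CCCCCCCCCCCCCCC[C@@H](O)C[C@@H](O)C[C@@H](O)C[C@@H](O)C/C=C\CO
F9 | step 3 | (2Z,5S,7S,9R,11R)-5,7,9,11-tetrahydroxyhexacos-2-enal | CCCCCCCCCCCCCCC[C@@H](O)C[C@@H](O)C[C@@H](O)C[C@@H](O)C/C=C\C=O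
F10 | step 3 | (6S)-6-[(2R,4R,6R)-2,4,6-trihydroxyhenicosyl]-5,6-dihydro-2H-pyran-2-ol (either configuration at C2) | CCCCCCCCCCCCCCC[C@@H](O)C[C@@H](O)C[C@@H](O)C[C@@H]1CC=CC(O)O1
F11 | step 5 | ethyl (5S,7S,9S)-9-[(tert-butyldimethylsilyl)oxy]-5,7-dihydroxy-11-oxohexacos-2-ynoate | CCCCCCCCCCCCCCCC(=O)C[C@@H](O[Si](C)(C)C(C)(C)C)C[C@@H](O)C[C@@H](O)CC#CC(=O)OCC
F12 | step 5 | ethyl (5S,7S,9S)-5,7,9-trihydroxy-11-oxohexacos-2-ynoate | CCCCCCCCCCCCCCCC(=O)C[C@@H](O)C[C@@H](O)C[C@@H](O)CC#CC(=O)OCC
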